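## Analysis of the target

The target is a fully substituted benzene ring, a 2,4,6-trihydroxybenzene-1,3-dicarbaldehyde (ring carbons a1–a6, a1 bonded to the side chain, a3 and a5 carrying the formyl groups), joined through the benzylic carbon Cb, which also bears an isobutyl group, to C1 of a trans-fused decalin made of ring A (C1–C2–C3–C4–C5–C10) and ring B (C5–C6–C7–C8–C9–C10). Six stereocentres are present: Cb (S), C1 (R), C4 (R), C5 (S), C7 (S) and C10 (R). With the angular methyl on C10 as the reference face, the Cb substituent on C1, the hydroxyl on C4 and the 2-hydroxypropan-2-yl group (carbinol carbon C11) on C7 are syn to it and H5 is anti, so in the chair–chair decalin the C1 and C7 substituents are equatorial and the C4 hydroxyl is axial, 1,3-diaxial to the methyl. The tertiary alcohols at C4 and C11 ionise and eliminate under strong Brønsted or Lewis acids, and the diformylated triphenol is an acidic, electron-rich vinylogous acid, so it has to be completed and unmasked last under mild conditions. The difficulties are the quaternary C10 between the C1 and C5 stereocentres, the exocyclic stereocentre Cb lodged between a neopentyl-type ring carbon and an aryl ring with two ortho oxygens, and aromatic chemistry that must coexist with the tertiary carbinols. The strategy rests on the fact that ring B, with the methyl-bearing C10, its neighbour C5, the C7 substituent in the right absolute configuration and C11 at the alcohol level, is the ring of hydrated (R)-carvone, in which C9 is the carbonyl carbon and C10=C5 the enone double bond. Ring A then lacks only the four carbons C1–C4, attached to C10 and C5, with oxygen on C4 and a handle on C1; a cyclobutene-1,2-diol derivative leaves exactly this behind once its two sp2 carbons are added across C10=C5 and the bond between them is cut. A ground-state alkylation of a C10 enolate would place the new bond cis to the C7 substituent, the wrong way round, whereas photochemical bonding that starts at C5 should put both new bonds trans to it.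

## Retrosynthetic reasoning

**Protecting groups (28 ⇐ 27 ⇐ 26).** The last two operations remove the two triethylsilyl ethers of 27 and, before that, the three methyl ethers of 26. The phenols stay methylated until both aldehydes are present, because every methoxy group is then ortho or para to a formyl group and can be removed by a soft nucleophile under basic conditions. The tertiary C4 and C11 oxygens tolerate this, whereas a strongly Lewis-acidic ether cleavage would ionise them.

**Formyl groups (26 ⇐ 25 ⇐ 24 ⇐ 23).** The a3–CHO and a5–CHO bonds are cut. The two open ring positions of 23 are each flanked by two methoxy groups, so they brominate readily to give 24; the dilithio compound 25 then takes up two formyl groups. This avoids Lewis-acidic formylation in the presence of the tertiary silyl ethers, and the aldehydes arrive only after all cation and organometallic chemistry at Cb is over.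

**Cb–H and Cb–a1 (23 ⇐ 22 ⇐ 18 + 19).** Cb is disconnected to a planar benzylic cation derived from the tertiary alcohol 22, which in turn comes from ketone 18 and the aryl nucleophile 21 (made from 19 through 20). Both epimers of 22 give the same cation, so no selectivity is needed in the addition. The configuration is decided when a hydride donor attacks the cation, which is held in one rotamer by allylic 1,3-strain between the ring and the ortho methoxy groups. Hydride is delivered last because the model predicts the S configuration for that order.

**Cb–CH2, C1–Cb and C1–H (18 ⇐ 17 ⇐ 15 + 16; 15 ⇐ 14 ⇐ 13).** The isobutyl group is detached as the Grignard reagent 16 adding to the amide 15. The carbonyl carbon Cb is detached from C1 by carbonylation of the enol triflate 14, which can only form towards C2 because C10 is quaternary. The hydrogen on C1 is added to the C1=C2 bond of 17 from the face anti to the angular methyl, which gives the equatorial acyl group; this is also the more stable epimer of an enolisable centre.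

**C4–CH3 (13 ⇐ 12 ⇐ 11).** The methyl carbinol is cut to the C4 ketone of dione 11. C1 is flanked by the quaternary C10, so a methyl nucleophile should choose C4. The axial approach to C4 is blocked by the syn-axial C10 methyl, so the nucleophile enters equatorially and leaves the hydroxyl axial, as required.

**C5 epimer and the C1–C4 bond (11 ⇐ 10 ⇐ 9 ⇐ 8).** The trans-dione 11 is the C5 epimer of the cis-dione 10; C5 is enolisable next to the C4 ketone. The two carbonyls of 10 are reconnected into the vicinal diol 9, whose glycol cleavage is strongly driven by the strain of the bicyclo[2.2.0]hexane. This turns a ring A problem into the problem of making the tricyclic bis-silyl ether 8.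

**C9 oxygen (8 ⇐ 7 ⇐ 6 ⇐ 5).** The carbonyl at C9 that the photochemistry requires is restored. It has to be removed before the diol is unveiled, because a free hydroxyl on C1 beta to a C9 ketone would open the C10–C1 bond by retro-aldol cleavage. The route goes through the enol triflate 6 and the alkene 7, which avoids a radical at C9 next to the strained ring.

**Key disconnection (5 ⇐ 3 + 4).** The C10–C1 and C5–C4 bonds are cut together, giving enone 3 and the symmetric alkene 4. The forward reaction has to make the quaternary C10 with its new bond anti to the C7 substituent. Nothing else about the adduct matters, because C1 and C4 become carbonyl carbons and C5 is equilibrated.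

**Enone (3 ⇐ 2 ⇐ 1).** The silyl ether 3 comes from the tertiary alcohol 2, the hydration product of (R)-carvone 1. This supplies C7, C11 with its oxygen, C10 with its methyl and the whole of ring B in two steps, and it removes the side-chain alkene that would otherwise react intramolecularly on irradiation.

## Alternatives that were turned down

**Alternative 1:** Ring B is disconnected at C7–C8 together with the C11–O bond. The aldoxime A1 already carries the complete Cb side chain, a C4 ketal, a prenyl group on C5 and the oxime-terminated two-carbon arm on C10. It is oxidised to the nitrile oxide A2, which adds intramolecularly to the trisubstituted alkene and gives the isoxazoline-fused trans-decalin A3.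
- For it: one step closes ring B, sets C7 and places oxygen on C11 with unambiguous regiochemistry. The aryl group is installed early, so no nucleophile has to be forced onto a hindered C1 ketone late on. On that point it is stronger than the chosen route.
- Against it: the isoxazoline leaves C8 at the ketone level after N–O cleavage, as a beta-hydroxy ketone prone to retro-aldol and dehydration, and this oxygen must then be removed. The electron-rich arene has to survive the oxidant that generates A2. Above all, A1 needs C1, C5, the quaternary C10 and Cb to be set on a monocyclic ring without the help of a decalin, so the hardest stereochemical problems move into the preparation of the precursor.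
- Comparison: the chosen strategy gets C7, C11–O and ring B from 1 for nothing, and spends its key step on the quaternary centre.

**Alternative 2:** Three bonds of the aromatic ring (a1–a2, a2–a3, a5–a6) are disconnected. Heating 3-ethoxycyclobutenone A4 with the siloxyalkyne A5 gives the differentiated phenol A6 through a vinylketene, a [2+2] addition, a second ring opening and a 6π closure.
- For it: no di-ortho-substituted aryl nucleophile has to add to a hindered ketone, and no benzylic cation is formed. The three phenolic oxygens come out differentiated (free, silyl, ethyl), so the final unmasking is gentler than a triple demethylation. On these points it is stronger.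
- Against it: the key step builds neither a terpene bond nor a stereocentre. Cb must already be set in A5, which itself needs several steps from a carboxylic acid derivative on a neopentyl-type carbon. A6 still lacks both formyl groups and keeps one alkyl ether.
- Comparison: the decalin would have to be made anyway, and the chosen strategy addresses that part. It also brings in the aryl unit from a commercial compound in one step, with a convergent and stereochemically argued reduction.

**Alternative 3:** Ring A is disconnected at C4–C5, with a temporary C6–C7 bond. In the dioxenone A7 the heterocycle is tethered through C3–C2–C1 to the quaternary C10, which bears a vinyl group. Irradiation gives the photoadduct A8; retro-aldol opening of its dioxanone would then release the C4 ketone and a C7 carboxyl group for later closure of ring B.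
- For it: the tether fixes the regiochemistry and the face of the photocycloaddition, and the C1 side chain is in place before any ring is made. On these points it is stronger than an intermolecular photoreaction followed by late work at C1.
- Against it: A7 is an acyclic compound in which Cb, C1 and the quaternary C10 must be set by acyclic stereocontrol. After fragmentation ring B still has to be closed at C7–C8 and C11 built from the carboxyl group. The risk therefore lies before and after the key step, not in it.
- Comparison: the chosen strategy adds ring A in one step to an enantiopure ring B that is two steps from 1.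

Key step: step 3

Remarks (conventions and one assumption): Atom labels C1–C11, Cb and a1–a6 are those defined in the analysis; "syn" and "anti" refer to the face of the C10 methyl. The photoadduct 5 is drawn as the cis-anti-cis isomer; its configurations at C1, C4 and C5 are later erased or equilibrated, so any adduct isomer with the same C10 configuration would serve equally.

## Route

Step 1
Reactants: 1 (R)-carvone
Product: 2 (5R)-5-(2-hydroxypropan-2-yl)-2-methylcyclohex-2-en-1-one
Conditions: 50% aq. H2SO4, 0 °C
Reagents that add atoms: water, O
Why: Acid-catalysed Markovnikov hydration of the 1,1-disubstituted alkene through the tertiary cation; the electron-poor enone double bond is not protonated at carbon, the stereocentre is not involved, and the low temperature limits aromatisation.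

Step 2
Reactants: 2 (5R)-5-(2-hydroxypropan-2-yl)-2-methylcyclohex-2-en-1-one
Product: 3 (5R)-2-methyl-5-[2-(triethylsilyloxy)propan-2-yl]cyclohex-2-en-1-one
Conditions: TESOTf, 2,6-lutidine, CH2Cl2, −78 °C
Reagents that add atoms: triethylsilyl trifluoromethanesulfonate, CC[Si](CC)(CC)OS(=O)(=O)C(F)(F)F
Why: Silylation of a tertiary alcohol with a silyl triflate and a hindered pyridine base; at low temperature the enone is not enolised, and the bulky ether later serves as the pseudo-equatorial control group on C7.

Step 3
Reactants: 3 (5R)-2-methyl-5-[2-(triethylsilyloxy)propan-2-yl]cyclohex-2-en-1-one; 4 1,2-bis(trimethylsilyloxy)cyclobutene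
Product: 5 cis-anti-cis photoadduct 1-methyl-2,5-bis(trimethylsilyloxy)-8-[2-(triethylsilyloxy)propan-2-yl]tricyclo[4.4.0.0(2,5)]decan-10-one (ketone at C9; silyloxy groups on C1 and C4; both new bonds anti to the C7 group)
Conditions: hν (medium-pressure Hg lamp, Pyrex filter, λ > 300 nm), 4 (4 equiv), degassed CH2Cl2, −40 °C
Reagents that add atoms: none
Why: Excitation of the enone and intersystem crossing give the twisted triplet, which is intercepted by the electron-rich alkene 4; bonding, most simply at the beta-carbon C5, gives a triplet 1,4-diradical that after spin inversion collapses at C10, so that C5–C4 and C10–C1 form in a stepwise [2+2] photocycloaddition. The closest known reaction type is the enone–alkene [2+2] photocycloaddition of cyclohexenones with 1,2-bis(silyloxy)cycloalkenes carried out ahead of a glycol cleavage. The one ring closed is the central cyclobutane (C1–C4–C5–C10), formed by radical–radical recombination of the 1,4-diradical, and it should be cis-fused to the cyclohexanone because a trans six–four junction on a bicyclo[2.2.0]hexane would be far more strained. C5 is set by axial bonding on the half-chair enone anti to the pseudo-equatorial silyloxypropyl group on C7; C10 follows from ring closure on the same face, which leaves its methyl syn to the C7 substituent as in the target; C1 and C4 are cis by the ring and are expected anti to the six-membered ring for steric reasons. Only the face selectivity at C10 has to hold, because C1 and C4 become carbonyl carbons and C5 is equilibrated later. Regiochemistry is no issue because 4 is symmetric, and the intramolecular [2+2] reaction open to 1 is excluded because the side-chain alkene has been hydrated.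

Step 4
Reactants: 5 cis-anti-cis photoadduct
Product: 6 C9 enol triflate of 5 (C8=C9)
Conditions: KHMDS, THF, −78 °C; PhNTf2, −78 → 0 °C
Reagents that add atoms: N-phenylbis(trifluoromethanesulfonimide), O=S(=O)(N(c1ccccc1)S(=O)(=O)C(F)(F)F)C(F)(F)F
Why: Enol triflate formation; the ketone can enolise only towards C8 because C10 is quaternary, the trimethylsilyl ethers survive the amide base, and the carbonyl is removed at this stage because a free C1 hydroxyl beta to it would cleave C10–C1 by retro-aldol reaction.

Step 5
Reactants: 6 C9 enol triflate
Product: 7 tricyclic C8=C9 alkene (bis-trimethylsilyl ether)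
Conditions: Pd(OAc)2 (cat.), PPh3, HCO2H, Et3N, DMF, 60 °C
Reagents that add atoms: none
Why: Palladium-catalysed reduction of an enol triflate by formate (oxidative addition to zerovalent palladium, exchange for formate, loss of CO2 to a palladium hydride, reductive elimination); no radical is generated at C9 next to the strained ring.

Step 6
Reactants: 7 tricyclic C8=C9 alkene
Product: 8 saturated tricycle with C9 methylene (1-methyl-2,5-bis(trimethylsilyloxy)-8-[2-(triethylsilyloxy)propan-2-yl]tricyclo[4.4.0.0(2,5)]decane)
Conditions: H2 (1 atm), Pd/C, EtOAc, rt
Reagents that add atoms: none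
Why: Heterogeneous hydrogenation of a cis-disubstituted ring alkene; no stereocentre is created, and ethyl acetate as solvent spares the silyl ethers.

Step 7
Reactants: 8 saturated tricycle
Product: 9 C1,C4-diol (cis-cyclobutane-1,2-diol of the tricycle; C11 triethylsilyl ether retained)
Conditions: K2CO3, MeOH, 0 °C → rt
Reagents that add atoms: none
Why: Base-catalysed methanolysis removes the two trimethylsilyl ethers, while the triethylsilyl ether on the hindered tertiary C11 should survive; with C9 now a methylene group the free diol has no retro-aldol pathway.

Step 8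
Reactants: 9 C1,C4-diol
Product: 10 cis-fused 10-methyl-7-[2-(triethylsilyloxy)propan-2-yl]decalin-1,4-dione (H5 syn to the C10 methyl)
Conditions: Pb(OAc)4, CH2Cl2, 0 °C
Reagents that add atoms: none
Why: Glycol cleavage through a cyclic plumbate of the cis-diol, driven by release of the bicyclo[2.2.0]hexane strain; cutting C1–C4 unveils ring A as a cyclohexane-1,4-dione, with C10 and C7 untouched.

Step 9
Reactants: 10 cis-fused decalin-1,4-dione
Product: 11 trans-fused 10-methyl-7-[2-(triethylsilyloxy)propan-2-yl]decalin-1,4-dione (H5 anti to the C10 methyl)
Conditions: NaOMe (cat.), MeOH, rt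
Reagents that add atoms: none
Why: Enolisation at C5 next to the C4 ketone equilibrates the ring fusion; the trans isomer should be favoured because the cis isomer, with ring B locked by the equatorial C7 group, must carry C4 axial on ring B and C9 axial on ring A; C10 and C7 cannot epimerise, and recovered cis isomer can be resubmitted.

Step 10
Reactants: 11 trans-fused decalin-1,4-dione
Product: 12 4-hydroxy-4-methyl-trans-decalin-1-one (C4 hydroxyl axial and syn to the C10 methyl; C4 methyl equatorial)
Conditions: MeMgBr (1.1 equiv), THF, −78 °C
Reagents that add atoms: methylmagnesium bromide, C[Mg]Br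
Why: Grignard addition to the less hindered ketone (C1 is flanked by the quaternary C10, as in 2,2-disubstituted cyclohexane-1,4-diones, which react at the remote carbonyl); the syn-axial C10 methyl blocks axial approach to C4, so methyl enters equatorially and sets C4 with the hydroxyl axial.

Step 11
Reactants: 12 4-hydroxy-4-methyl-trans-decalin-1-one
Product: 13 C4,C11-bis(triethylsilyl) ether of 12
Conditions: TESOTf, 2,6-lutidine, CH2Cl2, −78 → −20 °C
Reagents that add atoms: triethylsilyl trifluoromethanesulfonate, CC[Si](CC)(CC)OS(=O)(=O)C(F)(F)F
Why: Silyl triflates silylate even hindered axial tertiary alcohols; protection prevents alkoxide formation in the enolisation and organometallic steps that follow, and any silyl enol ether formed at C1 is hydrolysed on work-up.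

Step 12
Reactants: 13 bis(triethylsilyl) ether ketone
Product: 14 C1 enol triflate (C1=C2)
Conditions: KHMDS, THF, −78 °C; PhNTf2, −78 → 0 °C
Reagents that add atoms: N-phenylbis(trifluoromethanesulfonimide), O=S(=O)(N(c1ccccc1)S(=O)(=O)C(F)(F)F)C(F)(F)F
Why: Enol triflate formation; the C1 ketone can enolise only towards C2 because C10 is quaternary, so the regiochemistry is fixed.

Step 13
Reactants: 14 C1 enol triflate
Product: 15 C1=C2 unsaturated N-methoxy-N-methylcarboxamide (amide carbon = Cb)
Conditions: Pd(OAc)2 (cat.), dppp, CO (1 atm), MeNH(OMe)·HCl, Et3N, DMF, 60 °C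
Reagents that add atoms: carbon monoxide, [C-]#[O+]; N,O-dimethylhydroxylamine hydrochloride, CNOC.Cl
Why: Palladium-catalysed aminocarbonylation of an enol triflate (oxidative addition, CO insertion, aminolysis of the acylpalladium species), a reaction that works on enol triflates next to quaternary ring carbons; it forms the C1–Cb bond.

Step 14
Reactants: 15 unsaturated N-methoxy-N-methylcarboxamide; 16 isobutylmagnesium bromide
Product: 17 enone with a 3-methylbutanoyl group on C1 (C1=C2)
Conditions: 16, THF, 0 °C → rt
Reagents that add atoms: none
Why: Ketone synthesis from an N-methoxy-N-methylamide; the chelated tetrahedral intermediate prevents a second addition and collapses to the ketone only on work-up, and 1,2-addition is favoured over conjugate addition at the hindered ring carbon.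

Step 15
Reactants: 17 enone
Product: 18 saturated ketone with the 3-methylbutanoyl group equatorial on C1 (syn to the C10 methyl; H1 anti)
Conditions: H2 (1 atm), Pd/C, EtOAc, rt
Reagents that add atoms: none
Why: Heterogeneous hydrogenation delivers hydrogen to C1 from the face anti to the angular methyl, as with ring enones next to an angular methyl group; the resulting equatorial acyl epimer is also the thermodynamic one at this enolisable centre, so C1 is set reliably.

Step 16
Reactants: 18 saturated isobutyl ketone; 19 1-bromo-2,4,6-trimethoxybenzene
Product: 22 Cb tertiary alcohol bearing isobutyl/2,4,6-trimethoxyphenyl/C1 (both Cb epimers; bis-TES ether), via 2,4,6-trimethoxyphenyllithium 20 (not isolated), via dichloro(2,4,6-trimethoxyphenyl)cerium 21 (not isolated)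
Conditions: 19, n-BuLi, THF, −78 °C; CeCl3, −78 °C; then 18, −78 → 0 °C
Reagents that add atoms: none
Why: Bromine–lithium exchange followed by transmetalation gives an organocerium reagent, whose low basicity and high oxophilicity favour 1,2-addition to a hindered, enolisable ketone; the configuration at Cb is irrelevant because both epimers give the same cation in the next step.

Step 17
Reactants: 22 Cb tertiary alcohol (both epimers)
Product: 23 (S)-Cb compound: Cb–H bearing isobutyl, 2,4,6-trimethoxyphenyl and C1 (bis-TES ether)
Conditions: Et3SiH, CF3CO2H, CH2Cl2, −78 → −30 °C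
Reagents that add atoms: none
Why: Ionic hydrogenation: the alcohol ionises to a benzylic cation strongly stabilised by three methoxy groups and is reduced by the silane; allylic 1,3-strain with the ortho methoxy groups should hold C1–H in the cation plane on the aryl side, so hydride enters on the C2 side, anti to the quaternary C10, which corresponds to the S configuration. Any styrene formed by proton loss re-ionises to the same cation (reprotonation at C1 anti to the methyl), and the tertiary silyl ethers at C4 and C11 should not ionise at this temperature.

Step 18
Reactants: 23 (S)-Cb trimethoxyphenyl compound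
Product: 24 a3,a5-dibromide of 23
Conditions: NBS (2.1 equiv), MeCN, 0 °C, dark
Reagents that add atoms: N-bromosuccinimide, O=C1CCC(=O)N1Br
Why: Electrophilic aromatic bromination of the two free ring positions, each activated by two flanking methoxy groups; polar, dark conditions keep the benzylic C–H out of play.

Step 19
Reactants: 24 a3,a5-dibromide
Product: 26 a3,a5-dicarbaldehyde of 23 (tri-O-methyl ether; bis-TES ether), via a3,a5-dilithio arene 25 (not isolated)
Conditions: t-BuLi (4.4 equiv), THF, −78 °C; DMF, −78 → 0 °C; aq. NH4Cl
Reagents that add atoms: N,N-dimethylformamide, CN(C)C=O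
Why: Double bromine–lithium exchange (each aryllithium stabilised by two ortho methoxy groups) and formylation with a formamide, as used for dibromo-dimethoxyarenes; the sequence is free of Lewis acids and so compatible with the tertiary silyl ethers.

Step 20
Reactants: 26 a3,a5-dicarbaldehyde tri-O-methyl ether
Product: 27 C4,C11-bis(triethylsilyl) ether of the target (free triphenol dialdehyde)
Conditions: NaSEt (excess), DMF, 110 °C; dilute HCl work-up
Reagents that add atoms: none
Why: SN2 demethylation of aryl methyl ethers by thiolate; every methoxy group is ortho or para to a formyl group, so each phenoxide is a stabilised leaving group, and the basic conditions leave the tertiary silyl ethers and the carbon skeleton untouched.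

Step 21
Reactants: 27 bis(triethylsilyl) ether of the target
Product: 28 target, 5-[(1S)-1-[(1R,4R,4aS,6S,8aR)-4-hydroxy-6-(2-hydroxypropan-2-yl)-4,8a-dimethyldecahydronaphthalen-1-yl]-3-methylbutyl]-2,4,6-trihydroxybenzene-1,3-dicarbaldehyde
Conditions: HF·pyridine, THF, 0 °C → rt
Reagents that add atoms: none
Why: Fluoride-mediated cleavage of the two tertiary triethylsilyl ethers under weakly acidic conditions that the phenols, aldehydes and tertiary alcohols should tolerate; no stereocentre is touched.

## Compound list

1 | (R)-carvone | CC1=CC[C@@H](C(C)=C)CC1=O | starting material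
2 | (5R)-5-(2-hydroxypropan-2-yl)-2-methylcyclohex-2-en-1-one | CC1=CC[C@@H](C(C)(C)O)CC1=O | intermediate
3 | (5R)-2-methyl-5-[2-(triethylsilyloxy)propan-2-yl]cyclohex-2-en-1-one | CC1=CC[C@@H](C(C)(C)O[Si](CC)(CC)CC)CC1=O | intermediate
4 | 1,2-bis(trimethylsilyloxy)cyclobutene | C[Si](C)(C)OC1=C(O[Si](C)(C)C)CC1 | starting material
5 | cis-anti-cis photoadduct, 1-methyl-2,5-bis(trimethylsilyloxy)-8-[2-(triethylsilyloxy)propan-2-yl]tricyclo[4.4.0.0(2,5)]decan-10-one | C[Si](C)(C)O[C@@]13CC[C@@]3(O[Si](C)(C)C)[C@@H]2C[C@@H](C(C)(C)O[Si](CC)(CC)CC)CC(=O)[C@]12C | intermediate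
6 | C9 enol triflate of 5 (C8=C9) | C[Si](C)(C)O[C@@]13CC[C@@]3(O[Si](C)(C)C)[C@@H]2C[C@@H](C(C)(C)O[Si](CC)(CC)CC)C=C(OS(=O)(=O)C(F)(F)F)[C@]12C | intermediate
7 | tricyclic C8=C9 alkene, bis-trimethylsilyl ether | C[Si](C)(C)O[C@@]13CC[C@@]3(O[Si](C)(C)C)[C@@H]2C[C@@H](C(C)(C)O[Si](CC)(CC)CC)C=C[C@]12C | intermediate
8 | saturated tricycle with C9 methylene, bis-trimethylsilyl ether | C[Si](C)(C)O[C@@]13CC[C@@]3(O[Si](C)(C)C)[C@@H]2C[C@@H](C(C)(C)O[Si](CC)(CC)CC)CC[C@]12C | intermediate
9 | C1,C4-diol of the tricycle (cis-cyclobutane-1,2-diol) | O[C@@]13CC[C@@]3(O)[C@@H]2C[C@@H](C(C)(C)O[Si](CC)(CC)CC)CC[C@]12C | intermediate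
10 | cis-fused 10-methyl-7-[2-(triethylsilyloxy)propan-2-yl]decalin-1,4-dione (H5 syn to C10 methyl) | O=C1CCC(=O)[C@@H]2C[C@@H](C(C)(C)O[Si](CC)(CC)CC)CC[C@]12C | intermediate
11 | trans-fused 10-methyl-7-[2-(triethylsilyloxy)propan-2-yl]decalin-1,4-dione (H5 anti to C10 methyl) | O=C1CCC(=O)[C@H]2C[C@@H](C(C)(C)O[Si](CC)(CC)CC)CC[C@]12C | intermediate
12 | 4-hydroxy-4-methyl-trans-decalin-1-one (C4 hydroxyl axial, syn to C10 methyl) | O=C1CC[C@@](C)(O)[C@H]2C[C@@H](C(C)(C)O[Si](CC)(CC)CC)CC[C@]12C | intermediate
13 | C4,C11-bis(triethylsilyl) ether of 12 | O=C1CC[C@@](C)(O[Si](CC)(CC)CC)[C@H]2C[C@@H](C(C)(C)O[Si](CC)(CC)CC)CC[C@]12C | intermediate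
14 | C1 enol triflate (C1=C2) | O=S(=O)(OC1=CC[C@@](C)(O[Si](CC)(CC)CC)[C@H]2C[C@@H](C(C)(C)O[Si](CC)(CC)CC)CC[C@]12C)C(F)(F)F | intermediate
15 | C1=C2 unsaturated N-methoxy-N-methylcarboxamide on C1 | CON(C)C(=O)C1=CC[C@@](C)(O[Si](CC)(CC)CC)[C@H]2C[C@@H](C(C)(C)O[Si](CC)(CC)CC)CC[C@]12C | intermediate
16 | isobutylmagnesium bromide | CC(C)C[Mg]Br | starting material
17 | enone with 3-methylbutanoyl group on C1 (C1=C2) | CC(C)CC(=O)C1=CC[C@@](C)(O[Si](CC)(CC)CC)[C@H]2C[C@@H](C(C)(C)O[Si](CC)(CC)CC)CC[C@]12C | intermediate
18 | saturated ketone, 3-methylbutanoyl group equatorial on C1 (syn to C10 methyl) | CC(C)CC(=O)[C@H]1CC[C@@](C)(O[Si](CC)(CC)CC)[C@H]2C[C@@H](C(C)(C)O[Si](CC)(CC)CC)CC[C@]12C | intermediate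
19 | 1-bromo-2,4,6-trimethoxybenzene | COc1cc(OC)c(Br)c(OC)c1 | starting material
20 | 2,4,6-trimethoxyphenyllithium | [Li]c1c(OC)cc(OC)cc1OC | intermediate
21 | dichloro(2,4,6-trimethoxyphenyl)cerium | Cl[Ce](Cl)c1c(OC)cc(OC)cc1OC | intermediate
22 | Cb tertiary alcohol bearing isobutyl, 2,4,6-trimethoxyphenyl and C1 (both Cb epimers) | CC(C)CC(O)(c1c(OC)cc(OC)cc1OC)[C@H]1CC[C@@](C)(O[Si](CC)(CC)CC)[C@H]2C[C@@H](C(C)(C)O[Si](CC)(CC)CC)CC[C@]12C | intermediate
23 | (S)-Cb compound with 2,4,6-trimethoxyphenyl group, bis-TES ether | CC(C)C[C@H](c1c(OC)cc(OC)cc1OC)[C@H]1CC[C@@](C)(O[Si](CC)(CC)CC)[C@H]2C[C@@H](C(C)(C)O[Si](CC)(CC)CC)CC[C@]12C | intermediate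
24 | a3,a5-dibromide of 23 | CC(C)C[C@H](c1c(OC)c(Br)c(OC)c(Br)c1OC)[C@H]1CC[C@@](C)(O[Si](CC)(CC)CC)[C@H]2C[C@@H](C(C)(C)O[Si](CC)(CC)CC)CC[C@]12C | intermediate
25 | a3,a5-dilithio arene | CC(C)C[C@H](c1c(OC)c([Li])c(OC)c([Li])c1OC)[C@H]1CC[C@@](C)(O[Si](CC)(CC)CC)[C@H]2C[C@@H](C(C)(C)O[Si](CC)(CC)CC)CC[C@]12C | intermediate
26 | a3,a5-dicarbaldehyde, tri-O-methyl ether, bis-TES ether | CC(C)C[C@H](c1c(OC)c(C=O)c(OC)c(C=O)c1OC)[C@H]1CC[C@@](C)(O[Si](CC)(CC)CC)[C@H]2C[C@@H](C(C)(C)O[Si](CC)(CC)CC)CC[C@]12C | intermediate
27 | C4,C11-bis(triethylsilyl) ether of the target | CC(C)C[C@H](c1c(O)c(C=O)c(O)c(C=O)c1O)[C@H]1CC[C@@](C)(O[Si](CC)(CC)CC)[C@H]2C[C@@H](C(C)(C)O[Si](CC)(CC)CC)CC[C@]12C | intermediate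
28 | 5-[(1S)-1-[(1R,4R,4aS,6S,8aR)-4-hydroxy-6-(2-hydroxypropan-2-yl)-4,8a-dimethyldecahydronaphthalen-1-yl]-3-methylbutyl]-2,4,6-trihydroxybenzene-1,3-dicarbaldehyde | CC(C)C[C@H](c1c(O)c(C=O)c(O)c(C=O)c1O)[C@H]1CC[C@@](C)(O)[C@H]2C[C@@H](C(C)(C)O)CC[C@]12C | target

## Step count and risks

Total step count: 21. Longest linear sequence: 21 steps from (R)-carvone 1; compounds 4, 16 and 19 are purchased.

**Step 3 (key step).**
- What may go wrong: insufficient face selectivity at C10 (bonding syn to the C7 substituent, or a first bond at C10, where the face is less biased), together with enone dimerisation or loss of silyl groups on long irradiation. A wrong configuration at the quaternary C10 cannot be corrected later.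
- Fallback: form the same two bonds on the ground-state surface by a Lewis-acid-catalysed Diels–Alder reaction, which is dependably anti-selective with 5-substituted 2-methylcyclohexenones, and introduce the ring A oxygens afterwards. Setting out from 3, buta-1,3-diene and EtAlCl2 in toluene should give the cis-fused octalone F1 with the diene anti to the C7 group. Wolff–Kishner reduction removes the C9 carbonyl and gives the octalin F2 (the tertiary silyl ether is restored with TESOTf if it is lost). Br2 adds to C2=C3 to give the dibromide F3, and DBU eliminates twice to the ring A diene F4. Singlet oxygen (O2, hν, tetraphenylporphyrin) gives the 1,4-endoperoxide F5; H2 over Pd/C reduces the O–O bond and the alkene to the cis-1,4-diol F6; Swern oxidation returns to dione 10. This takes seven steps in place of the six of steps 3 to 8.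

**Step 17.**
- What may go wrong: low or reversed facial selectivity in hydride delivery to the benzylic cation (reaction through another rotamer), slow re-ionisation of styrenes formed by proton loss, or cleavage of the tertiary silyl ethers if the temperature rises.
- Fallback: reverse the order in which the two Cb substituents arrive, so that the carbon chain and not hydride is delivered to the cation; with the same facial preference this inverts the configuration at Cb. It helps only if the face preference of the cation itself is opposite to the one assumed. Setting out from 15, hydrogenation (H2, Pd/C) gives the saturated amide F7 with H1 anti to the methyl, and DIBAL-H reduces it to the aldehyde F8. Addition of the aryllithium 20 gives the secondary benzylic alcohol F9. Ionisation with BF3·OEt2 in the presence of methallyltrimethylsilane at −78 °C (an SN1 allylation of the Hosomi–Sakurai type) gives the methallyl compound F10, and hydrogenation of its 1,1-disubstituted alkene returns to 23.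

**Step 16.**
- What may go wrong: enolisation of the hindered ketone in place of addition of the di-ortho-substituted aryl nucleophile, so that 18 is recovered.
- Fallback: replace the carbonyl addition by a cross-coupling and reach the same cation from an alkene. From 18, KHMDS and PhNTf2 give the enol triflate F11. Negishi coupling with the arylzinc chloride F12 (from 20 and ZnCl2) under Pd2(dba)3/SPhos gives the styrene F13. With CF3CO2H and Et3SiH, protonation at the alkene CH generates the cation of step 17, and the sequence returns at 23 without passing through 22.

**Step 19.**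
- What may go wrong: exchange of only one bromine, or protonation of the dilithio species before it is formylated, giving mono-aldehyde or debrominated material.
- Fallback: double electrophilic formylation of 23 itself by the Rieche reaction (Cl2CHOMe activated by AgOTf or TiCl4, CH2Cl2, −78 °C), going from 23 directly to 26 without 24 or 25; a silyl ether lost on the way would be restored with TESOTf. No new compound is made.

**Step 20.**
- What may go wrong: the demethylation stalling after one or two methyl groups, because each phenoxide formed deactivates the ring, or reversible thiolate addition to the aldehydes leading to side reactions at high temperature.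
- Fallback: change from nucleophilic attack on the methyl groups under basic conditions to chelation-assisted Lewis-acid cleavage with MgI2 etherate in toluene. Every methoxy group has a formyl oxygen ortho to it to bind magnesium while iodide removes the methyl group. This goes from 26 to 27 and makes no new compound.

## Further compounds

F1 | step 3 | cis-fused Diels–Alder adduct of 3 with buta-1,3-diene (C9 ketone, C2=C3) | C1C=CC[C@@H]2C[C@@H](C(C)(C)O[Si](CC)(CC)CC)CC(=O)[C@]12C
F2 | step 3 | cis-fused octalin with C9 methylene (C2=C3) | C1C=CC[C@@H]2C[C@@H](C(C)(C)O[Si](CC)(CC)CC)CC[C@]12C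
F3 | step 3 | trans-2,3-dibromide of F2 | C1C(Br)C(Br)C[C@@H]2C[C@@H](C(C)(C)O[Si](CC)(CC)CC)CC[C@]12C
F4 | step 3 | ring A 1,3-diene (C1=C2, C3=C4) | C1=CC=C[C@@H]2C[C@@H](C(C)(C)O[Si](CC)(CC)CC)CC[C@]12C
F5 | step 3 | C1,C4-endoperoxide (C2=C3) | C13C=CC(OO3)[C@@H]2C[C@@H](C(C)(C)O[Si](CC)(CC)CC)CC[C@]12C
F6 | step 3 | cis-fused decalin-1,4-diol (cis diol) | OC1CCC(O)[C@@H]2C[C@@H](C(C)(C)O[Si](CC)(CC)CC)CC[C@]12C
F7 | step 17 | saturated N-methoxy-N-methylcarboxamide on C1 (equatorial) | CON(C)C(=O)[C@H]1CC[C@@](C)(O[Si](CC)(CC)CC)[C@H]2C[C@@H](C(C)(C)O[Si](CC)(CC)CC)CC[C@]12C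
F8 | step 17 | C1 carbaldehyde (equatorial) | O=C[C@H]1CC[C@@](C)(O[Si](CC)(CC)CC)[C@H]2C[C@@H](C(C)(C)O[Si](CC)(CC)CC)CC[C@]12C
F9 | step 17 | secondary benzylic alcohol at Cb with 2,4,6-trimethoxyphenyl (both epimers) | OC(c1c(OC)cc(OC)cc1OC)[C@H]1CC[C@@](C)(O[Si](CC)(CC)CC)[C@H]2C[C@@H](C(C)(C)O[Si](CC)(CC)CC)CC[C@]12C
F10 | step 17 | (S)-Cb methallyl compound | CC(=C)C[C@H](c1c(OC)cc(OC)cc1OC)[C@H]1CC[C@@](C)(O[Si](CC)(CC)CC)[C@H]2C[C@@H](C(C)(C)O[Si](CC)(CC)CC)CC[C@]12C
F11 | step 16 | enol triflate of 18 (Cb=CH, either geometry) | CC(C)C=C(OS(=O)(=O)C(F)(F)F)[C@H]1CC[C@@](C)(O[Si](CC)(CC)CC)[C@H]2C[C@@H](C(C)(C)O[Si](CC)(CC)CC)CC[C@]12C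
F12 | step 16 | chloro(2,4,6-trimethoxyphenyl)zinc | Cl[Zn]c1c(OC)cc(OC)cc1OC
F13 | step 16 | styrene with 2,4,6-trimethoxyphenyl on Cb (Cb=CH, either geometry) | CC(C)C=C(c1c(OC)cc(OC)cc1OC)[C@H]1CC[C@@](C)(O[Si](CC)(CC)CC)[C@H]2C[C@@H](C(C)(C)O[Si](CC)(CC)CC)CC[C@]12C
F0 | step 19 | none | none
F0 | step 20 | none | none
A1 | alternative 1 | aldoxime precursor (ring A with Cb side chain, C4 ketal, prenyl on C5, oxime arm on C10) | CC(C)C[C@H](c1c(OC)cc(OC)cc1OC)[C@H]1CCC3(OCCO3)[C@@H](CC=C(C)C)[C@]1(C)CC=NO
A2 | alternative 1 | nitrile oxide derived from A1 | CC(C)C[C@H](c1c(OC)cc(OC)cc1OC)[C@H]1CCC3(OCCO3)[C@@H](CC=C(C)C)[C@]1(C)CC#[N+][O-]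
A3 | alternative 1 | trans-decalin fused to a 5,5-dimethylisoxazoline at C7–C8, C4 ketal | CC(C)C[C@H](c1c(OC)cc(OC)cc1OC)[C@H]1CCC3(OCCO3)[C@H]2C[C@@H]4C(=NOC4(C)C)C[C@]12C
A4 | alternative 2 | 3-ethoxycyclobut-2-en-1-one | CCOC1=CC(=O)C1
A5 | alternative 2 | triisopropylsiloxyalkyne on Cb | CC(C)C[C@H](C#CO[Si](C(C)C)(C(C)C)C(C)C)[C@H]1CC[C@@](C)(O[Si](CC)(CC)CC)[C@H]2C[C@@H](C(C)(C)O[Si](CC)(CC)CC)CC[C@]12C
A6 | alternative 2 | differentiated triphenol derivative on Cb (free phenol, silyl ether, ethyl ether; a3 and a5 unsubstituted) | CC(C)C[C@H](c1c(O)cc(OCC)cc1O[Si](C(C)C)(C(C)C)C(C)C)[C@H]1CC[C@@](C)(O[Si](CC)(CC)CC)[C@H]2C[C@@H](C(C)(C)O[Si](CC)(CC)CC)CC[C@]12C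
A7 | alternative 3 | dioxenone tethered through C3–C2–C1 to the vinyl-bearing quaternary C10 | CC(C)C[C@H](c1c(OC)cc(OC)cc1OC)[C@@H](CCC1=CC(=O)OC(C)(C)O1)[C@](C)(C=C)CCO[Si](C)(C)C(C)(C)C
A8 | alternative 3 | photoadduct with ring A fused to a cyclobutane and a dioxanone | CC(C)C[C@H](c1c(OC)cc(OC)cc1OC)[C@H]1CC[C@@]23OC(C)(C)OC(=O)[C@@H]2C[C@H]3[C@]1(C)CCO[Si](C)(C)C(C)(C)C
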